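**Retrosynthetic overview**
- The plan rests on ring C, the 4-pyranone. Its carbonyl carbon C4 lies between C4a of ring A and C3, and C2 is a lone CH bound only to C3 and O1. The ring is therefore the sum of an ortho-iodophenol (O1, C8a, C4a), carbon monoxide (C4) and a 1-arylvinyl boronate (C3, C2, ring B).
- Target ⇒ (loss of two MOM groups, C2–C3 dehydrogenation) racemic isoflavanone ⇒ (C4a–C4, C4–C3 and O1–C2 made in one operation) 2-iodo-5-(methoxymethoxy)phenol + CO + chromenyl vinyl boronate.
- Vinyl boronate ⇒ enol triflate ⇒ methyl ketone ⇒ 6-bromochromene ⇒ (propargyl Claisen, ring D) aryl 1,1-dimethylpropargyl ether ⇒ 6-bromoisovanillin + 3-chloro-3-methylbut-1-yne. The formyl group is exchanged for the 5-oxygen by Baeyer–Villiger oxidation before the ring D olefin exists.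
- Iodophenol ⇒ resorcinol monobenzoate by para-iodination, MOM protection and debenzoylation.
- Ring order: rings A and B are bought as benzenes, ring D closes in step 7, ring C closes in step 11 and is aromatised in step 12.

Key step: step 11

Assumption: 2-bromo-5-hydroxy-4-methoxybenzaldehyde (6-bromoisovanillin) is taken as a catalogue compound. It already carries the halogen at the future chromene C6, so no electrophilic bromination of an oxidation-prone chromenol is needed.

**Step 1**
Reactants: 1 resorcinol monobenzoate (3-hydroxyphenyl benzoate)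
Product: 2 5-hydroxy-2-iodophenyl benzoate
Conditions: ICl (1.05 equiv), AcOH, rt
Reagents that add atoms: iodine monochloride, ClI
Why: Electrophilic aromatic iodination should be steered by the free hydroxyl, a much stronger donor than the benzoyloxy group, to its para position, which is the carbon next to the ester oxygen that later becomes O1.

**Step 2**
Reactants: 2 5-hydroxy-2-iodophenyl benzoate
Product: 3 2-iodo-5-(methoxymethoxy)phenyl benzoate
Conditions: MOMCl, i-Pr2NEt, CH2Cl2, 0 °C → rt
Reagents that add atoms: chloromethyl methyl ether (MOMCl), COCCl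
Why: O-alkylation of the only free phenol (MOM ether formation) under amine base should leave the aryl benzoate and the iodide untouched, and the meta relationship of the two oxygens rules out acyl migration.

**Step 3**
Reactants: 3 2-iodo-5-(methoxymethoxy)phenyl benzoate
Product: 4 2-iodo-5-(methoxymethoxy)phenol
Conditions: K2CO3 (0.5 equiv), MeOH, rt
Reagents that add atoms: none
Why: Base-promoted transesterification (methanolysis) of the activated aryl ester should free the phenol ortho to iodine, while the MOM acetal and the C–I bond are inert to mild base.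

**Step 4**
Reactants: 5 2-bromo-5-hydroxy-4-methoxybenzaldehyde (6-bromoisovanillin); 6 3-chloro-3-methylbut-1-yne
Product: 7 2-bromo-4-methoxy-5-[(2-methylbut-3-yn-2-yl)oxy]benzaldehyde
Conditions: 6 (1.5 equiv), DBU, CuCl2 (1 mol %), MeCN, 0 °C → rt
Reagents that add atoms: none
Why: Copper-catalysed propargylic etherification of a phenoxide with a tertiary propargylic chloride should give the hindered tertiary aryl ether under conditions mild enough for the aldehyde and the aryl bromide.

**Step 5**
Reactants: 7 2-bromo-4-methoxy-5-[(2-methylbut-3-yn-2-yl)oxy]benzaldehyde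
Product: 9 2-bromo-4-methoxy-5-[(2-methylbut-3-yn-2-yl)oxy]phenol, via aryl formate 8 (not isolated)
Conditions: mCPBA, CH2Cl2, 0 °C → rt, aq NaHCO3 wash; then K2CO3 (0.2 equiv), MeOH, rt
Reagents that add atoms: 3-chloroperoxybenzoic acid (mCPBA), O=C(OO)c1cccc(Cl)c1
Why: In this Baeyer–Villiger (Dakin-type) oxidation the aryl group, activated by the para methoxy group, should migrate to oxygen and the formate then falls to methanolysis, and because the step precedes chromene formation the peracid meets only an inert terminal alkyne.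

**Step 6**
Reactants: 9 2-bromo-4-methoxy-5-[(2-methylbut-3-yn-2-yl)oxy]phenol
Product: 10 1-bromo-5-methoxy-2-(methoxymethoxy)-4-[(2-methylbut-3-yn-2-yl)oxy]benzene
Conditions: MOMCl, i-Pr2NEt, CH2Cl2, 0 °C → rt
Reagents that add atoms: chloromethyl methyl ether (MOMCl), COCCl
Why: MOM ether formation on the single phenol masks the future 2'-hydroxyl with a group that withstands heat, organolithium, strong base and palladium catalysis and also chelates the later aryllithium.

**Step 7**
Reactants: 10 1-bromo-5-methoxy-2-(methoxymethoxy)-4-[(2-methylbut-3-yn-2-yl)oxy]benzene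
Product: 12 6-bromo-8-methoxy-5-(methoxymethoxy)-2,2-dimethyl-2H-chromene, via ortho-allenylphenol 11 (not isolated)
Conditions: o-xylene, 140 °C (reflux), Ar
Reagents that add atoms: none
Why: The aromatic propargyl Claisen rearrangement can only end at the one unsubstituted ortho carbon (the other bears OMe), and the allenylphenol should close ring D by 1,5-hydrogen shift and 6π oxa-electrocyclisation, placing the pyran between the ring oxygen and the MOM-protected oxygen.

**Step 8**
Reactants: 12 6-bromo-8-methoxy-5-(methoxymethoxy)-2,2-dimethyl-2H-chromene; 13 N-methoxy-N-methylacetamide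
Product: 15 1-[8-methoxy-5-(methoxymethoxy)-2,2-dimethyl-2H-chromen-6-yl]ethan-1-one, via aryllithium 14 (not isolated)
Conditions: n-BuLi (1.05 equiv), THF, −78 °C; then 13, −78 → 0 °C; H2O quench
Reagents that add atoms: none
Why: Bromine–lithium exchange should give an aryllithium chelated by the ortho MOM group, and the Weinreb ketone synthesis stops at the ketone because the tetrahedral chelate survives until the quench.

**Step 9**
Reactants: 15 1-[8-methoxy-5-(methoxymethoxy)-2,2-dimethyl-2H-chromen-6-yl]ethan-1-one
Product: 17 1-[8-methoxy-5-(methoxymethoxy)-2,2-dimethyl-2H-chromen-6-yl]vinyl trifluoromethanesulfonate, via potassium enolate 16 (not isolated)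
Conditions: KHMDS, THF, −78 °C; then PhNTf2, −78 → 0 °C; filtration through Et3N-deactivated silica
Reagents that add atoms: N-phenylbis(trifluoromethanesulfonimide) (PhNTf2), O=S(=O)(N(c1ccccc1)S(=O)(=O)C(F)(F)F)C(F)(F)F
Why: Enolate O-sulfonylation (enol triflate formation) is unambiguous because the methyl group is the only enolisable position, and the neutral triflyl donor avoids acid that would ionise the product.

**Step 10**
Reactants: 17 1-[8-methoxy-5-(methoxymethoxy)-2,2-dimethyl-2H-chromen-6-yl]vinyl trifluoromethanesulfonate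
Product: 18 2-{1-[8-methoxy-5-(methoxymethoxy)-2,2-dimethyl-2H-chromen-6-yl]vinyl}-4,4,5,5-tetramethyl-1,3,2-dioxaborolane
Conditions: B2pin2 (1.1 equiv), PdCl2(PPh3)2 (3 mol %), PPh3 (6 mol %), KOPh (1.5 equiv), toluene, 50 °C
Reagents that add atoms: bis(pinacolato)diboron (B2pin2), CC1(C)OB(OC1(C)C)B1OC(C)(C)C(C)(C)O1
Why: Miyaura borylation of a 1-alkenyl triflate with the weak base KOPh at moderate temperature should install boron at the triflate carbon without follow-on Suzuki homocoupling.

**Step 11**
Reactants: 4 2-iodo-5-(methoxymethoxy)phenol; 18 2-{1-[8-methoxy-5-(methoxymethoxy)-2,2-dimethyl-2H-chromen-6-yl]vinyl}-4,4,5,5-tetramethyl-1,3,2-dioxaborolane; 19 carbon monoxide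
Product: 21 rac-3-[8-methoxy-5-(methoxymethoxy)-2,2-dimethyl-2H-chromen-6-yl]-7-(methoxymethoxy)chroman-4-one, via 2-arylpropenone 20 (not isolated)
Conditions: 4 (1 equiv), 18 (1.3 equiv), CO (5 bar), PdCl2(PPh3)2 (5 mol %), K2CO3 (3 equiv), anisole–H2O (20:1), 80 °C
Reagents that add atoms: none
Why: Oxidative addition of zerovalent palladium into the C–I bond of 4 and migratory insertion of CO should give an aroylpalladium iodide, which transmetalates with the base-activated boronate 18 and reductively eliminates to the 2-arylprop-2-en-1-one 20, so that C4a–C4 and C4–C3 arise in one catalytic cycle. The closest known reaction type is the carbonylative Suzuki–Miyaura coupling of aryl iodides with alkenylboron reagents to aryl vinyl ketones, which accepts free ortho hydroxyl groups, joined to the oxa-Michael closure by which 2'-hydroxy-α-arylacrylophenones collapse to isoflavanones. Ring C closes by 6-endo-trig conjugate addition of the ortho phenoxide (O1) to the unsubstituted methylene terminus (C2), since attack at the α-carbon is electronically mismatched. The one new stereocentre, C3, is set by unselective protonation of the resulting enolate, so 21 is racemic, which is harmless because C3 becomes sp2 in step 12. The selectivity needed is ketone formation over direct CO-free coupling and over capture of the acyl complex by phenoxide or water: the electron-rich aryl group of 4 migrates readily onto CO, the CO overpressure shortens the life of the arylpalladium stage, the ortho-substituted 1,1-disubstituted boronate transmetalates slowly enough for insertion to come first, and an excess of 18 with little water limits ester and acid formation. Immediate ring closure also removes the polymerisable enone from the mixture.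

**Step 12**
Reactants: 21 rac-3-[8-methoxy-5-(methoxymethoxy)-2,2-dimethyl-2H-chromen-6-yl]-7-(methoxymethoxy)chroman-4-one
Product: 22 3-[8-methoxy-5-(methoxymethoxy)-2,2-dimethyl-2H-chromen-6-yl]-7-(methoxymethoxy)-4H-chromen-4-one
Conditions: DDQ (1.5 equiv), 1,4-dioxane, 90 °C
Reagents that add atoms: none
Why: In this quinone dehydrogenation of an isoflavanone, hydride abstraction from C2 of the enol tautomer is assisted by O1 and proton loss gives the aromatic pyranone, while ring D offers no abstractable hydrogen because its C2 is quaternary.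

**Step 13**
Reactants: 22 3-[8-methoxy-5-(methoxymethoxy)-2,2-dimethyl-2H-chromen-6-yl]-7-(methoxymethoxy)-4H-chromen-4-one
Product: 23 7-hydroxy-3-(5-hydroxy-8-methoxy-2,2-dimethyl-2H-chromen-6-yl)-4H-chromen-4-one (target)
Conditions: conc. HCl (to ca. 0.5 M), MeOH–THF, 50 °C
Reagents that add atoms: none
Why: Acid-catalysed acetal exchange with methanol should remove both aryl MOM ethers, and dilute methanolic acid at moderate temperature is tolerated by the 2,2-dimethylchromene olefin and the isoflavone core of the achiral target.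

**Compound list**
1 | resorcinol monobenzoate | O=C(Oc1cccc(O)c1)c1ccccc1 | starting material
2 | 5-hydroxy-2-iodophenyl benzoate | O=C(Oc1cc(O)ccc1I)c1ccccc1 | intermediate
3 | 2-iodo-5-(methoxymethoxy)phenyl benzoate | O=C(Oc1cc(OCOC)ccc1I)c1ccccc1 | intermediate
4 | 2-iodo-5-(methoxymethoxy)phenol | Oc1cc(OCOC)ccc1I | intermediate
5 | 2-bromo-5-hydroxy-4-methoxybenzaldehyde | O=Cc1cc(O)c(OC)cc1Br | starting material
6 | 3-chloro-3-methylbut-1-yne | CC(C)(Cl)C#C | starting material
7 | 2-bromo-4-methoxy-5-[(2-methylbut-3-yn-2-yl)oxy]benzaldehyde | O=Cc1cc(OC(C)(C)C#C)c(OC)cc1Br | intermediate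
8 | 2-bromo-4-methoxy-5-[(2-methylbut-3-yn-2-yl)oxy]phenyl formate (not isolated) | O=COc1cc(OC(C)(C)C#C)c(OC)cc1Br | intermediate
9 | 2-bromo-4-methoxy-5-[(2-methylbut-3-yn-2-yl)oxy]phenol | Oc1cc(OC(C)(C)C#C)c(OC)cc1Br | intermediate
10 | 1-bromo-5-methoxy-2-(methoxymethoxy)-4-[(2-methylbut-3-yn-2-yl)oxy]benzene | COCOc1cc(OC(C)(C)C#C)c(OC)cc1Br | intermediate
11 | 4-bromo-6-methoxy-3-(methoxymethoxy)-2-(3-methylbuta-1,2-dien-1-yl)phenol (not isolated) | Oc1c(OC)cc(Br)c(OCOC)c1C=C=C(C)C | intermediate
12 | 6-bromo-8-methoxy-5-(methoxymethoxy)-2,2-dimethyl-2H-chromene | COCOc1c(Br)cc(OC)c2OC(C)(C)C=Cc12 | intermediate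
13 | N-methoxy-N-methylacetamide | CC(=O)N(C)OC | starting material
14 | [8-methoxy-5-(methoxymethoxy)-2,2-dimethyl-2H-chromen-6-yl]lithium (not isolated) | [Li]c1cc(OC)c2OC(C)(C)C=Cc2c1OCOC | intermediate
15 | 1-[8-methoxy-5-(methoxymethoxy)-2,2-dimethyl-2H-chromen-6-yl]ethan-1-one | CC(=O)c1cc(OC)c2OC(C)(C)C=Cc2c1OCOC | intermediate
16 | potassium 1-[8-methoxy-5-(methoxymethoxy)-2,2-dimethyl-2H-chromen-6-yl]ethen-1-olate (not isolated) | C=C([O-])c1cc(OC)c2OC(C)(C)C=Cc2c1OCOC.[K+] | intermediate
17 | 1-[8-methoxy-5-(methoxymethoxy)-2,2-dimethyl-2H-chromen-6-yl]vinyl trifluoromethanesulfonate | C=C(OS(=O)(=O)C(F)(F)F)c1cc(OC)c2OC(C)(C)C=Cc2c1OCOC | intermediate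
18 | 2-{1-[8-methoxy-5-(methoxymethoxy)-2,2-dimethyl-2H-chromen-6-yl]vinyl}-4,4,5,5-tetramethyl-1,3,2-dioxaborolane | C=C(B1OC(C)(C)C(C)(C)O1)c1cc(OC)c2OC(C)(C)C=Cc2c1OCOC | intermediate
19 | carbon monoxide | [C-]#[O+] | starting material
20 | 1-[2-hydroxy-4-(methoxymethoxy)phenyl]-2-[8-methoxy-5-(methoxymethoxy)-2,2-dimethyl-2H-chromen-6-yl]prop-2-en-1-one (not isolated) | C=C(C(=O)c1ccc(OCOC)cc1O)c1cc(OC)c2OC(C)(C)C=Cc2c1OCOC | intermediate
21 | rac-3-[8-methoxy-5-(methoxymethoxy)-2,2-dimethyl-2H-chromen-6-yl]-7-(methoxymethoxy)chroman-4-one (racemic at C3) | COCOc1ccc2c(c1)OCC(c1cc(OC)c3OC(C)(C)C=Cc3c1OCOC)C2=O | intermediate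
22 | 3-[8-methoxy-5-(methoxymethoxy)-2,2-dimethyl-2H-chromen-6-yl]-7-(methoxymethoxy)-4H-chromen-4-one | COCOc1ccc2c(c1)occ(-c1cc(OC)c3OC(C)(C)C=Cc3c1OCOC)c2=O | intermediate
23 | 7-hydroxy-3-(5-hydroxy-8-methoxy-2,2-dimethyl-2H-chromen-6-yl)-4H-chromen-4-one | COc1cc(-c2coc3cc(O)ccc3c2=O)c(O)c2c1OC(C)(C)C=C2 | target

**Step count**
Total step count: 13.
Longest linear sequence: 10 steps (steps 4–13, from 5). Steps 1–3 form the convergent branch.

**Steps most likely to fail**

1. **Step 11.**
   - Transmetalation of the hindered boronate may be too slow. The acylpalladium species would then be intercepted by phenoxide or water, the boronate would be lost by protodeboronation, or coupling would occur without uptake of CO.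
   - The fallback sets out from 12 and comes back at 22, leaving out steps 8–12.
   - Aryllithium 14, made as in step 8, is quenched with 2-isopropoxy-4,4,5,5-tetramethyl-1,3,2-dioxaborolane to give 2-[8-methoxy-5-(methoxymethoxy)-2,2-dimethyl-2H-chromen-6-yl]-4,4,5,5-tetramethyl-1,3,2-dioxaborolane F1.
   - In parallel, commercial 2,4-dihydroxyacetophenone is alkylated at its non-chelated 4-hydroxyl (MOMCl, K2CO3, acetone) to 1-[2-hydroxy-4-(methoxymethoxy)phenyl]ethan-1-one F2.
   - F2 is condensed with DMF dimethyl acetal to (E)-3-(dimethylamino)-1-[2-hydroxy-4-(methoxymethoxy)phenyl]prop-2-en-1-one F3.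
   - F3 is cyclised with I2 and pyridine in CHCl3 to 3-iodo-7-(methoxymethoxy)-4H-chromen-4-one F4.
   - Suzuki–Miyaura coupling of the boronate with the iodochromone (PdCl2(dppf), Na2CO3, DME–H2O, 80 °C) forms the C3–C1' bond on a ready-made pyranone and delivers 22 directly.

2. **Step 9.**
   - The aryl group carries ortho and para oxygen donors. The 1-arylvinyl triflate may therefore ionise or hydrolyse back to the ketone during work-up or on silica, or eliminate to the arylalkyne.
   - The fallback sets out from 15 and comes back at 18, leaving out steps 9 and 10.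
   - Condensation with 2,4,6-triisopropylbenzenesulfonyl hydrazide (THF, rt) gives the (E)-trisylhydrazone of 15 F5.
   - A Shapiro reaction (n-BuLi, 2.2 equiv, THF, −78 → 0 °C) then gives {1-[8-methoxy-5-(methoxymethoxy)-2,2-dimethyl-2H-chromen-6-yl]vinyl}lithium F6.
   - F6 is trapped at −78 °C with 2-isopropoxy-4,4,5,5-tetramethyl-1,3,2-dioxaborolane to give 18.

3. **Step 12.**
   - The quinone may attack the very electron-rich ring B or the chromene. The acidic hydroquinone formed may cause loss of a MOM group, or conversion may stall.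
   - The fallback sets out from 21 and comes back at 22.
   - Enolisation with in-situ trapping (LiHMDS in the presence of Me3SiCl, THF, −78 °C, so that the enolate is silylated before it can ring-open) gives the 4-(trimethylsilyloxy)-2H-chromene silyl enol ether of 21 F7.
   - Saegusa–Ito oxidation of F7 (Pd(OAc)2, 1.1 equiv, MeCN, rt) passes through an oxo-π-allylpalladium species and β-hydride elimination of a C2 hydrogen, giving 22 under neutral, non-quinone conditions.

**Further compounds**
F1 | step 11 | 2-[8-methoxy-5-(methoxymethoxy)-2,2-dimethyl-2H-chromen-6-yl]-4,4,5,5-tetramethyl-1,3,2-dioxaborolane | COCOc1c(B2OC(C)(C)C(C)(C)O2)cc(OC)c2OC(C)(C)C=Cc12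
F2 | step 11 | 1-[2-hydroxy-4-(methoxymethoxy)phenyl]ethan-1-one | CC(=O)c1ccc(OCOC)cc1O
F3 | step 11 | (E)-3-(dimethylamino)-1-[2-hydroxy-4-(methoxymethoxy)phenyl]prop-2-en-1-one | CN(C)/C=C/C(=O)c1ccc(OCOC)cc1O
F4 | step 11 | 3-iodo-7-(methoxymethoxy)-4H-chromen-4-one | COCOc1ccc2c(c1)occ(I)c2=O
F5 | step 9 | (E)-N'-{1-[8-methoxy-5-(methoxymethoxy)-2,2-dimethyl-2H-chromen-6-yl]ethylidene}-2,4,6-triisopropylbenzenesulfonohydrazide | C/C(=N\NS(=O)(=O)c1c(C(C)C)cc(C(C)C)cc1C(C)C)c1cc(OC)c2OC(C)(C)C=Cc2c1OCOC
F6 | step 9 | {1-[8-methoxy-5-(methoxymethoxy)-2,2-dimethyl-2H-chromen-6-yl]vinyl}lithium | [Li]C(=C)c1cc(OC)c2OC(C)(C)C=Cc2c1OCOC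
F7 | step 12 | {3-[8-methoxy-5-(methoxymethoxy)-2,2-dimethyl-2H-chromen-6-yl]-7-(methoxymethoxy)-2H-chromen-4-yl}oxy(trimethyl)silane | COCOc1ccc2c(c1)OCC(c1cc(OC)c3OC(C)(C)C=Cc3c1OCOC)=C2O[Si](C)(C)C
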